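**Retrosynthetic overview**

1. Core numbering (11-oxabicyclo[4.4.1]undecane): C1 = C(Me)–O, C2 = CH–O-isovaleryl, C3 = lactone O–CH, C4 = lactone β-CH, C5 = CH2, C6 = ether CH, C7 = CHMe, C8–C10 = CH2, O11 = bridging oxygen; ring A = oxepane O11/C1–C6, ring B = oxepane O11/C6–C10/C1.
2. Target ⇐ α-phosphono lactone 19 (Horner–Wadsworth–Emmons with CH2O) ⇐ trans-diol 15 (lactonisation on O-3, acylation of O-2) ⇐ bridged keto phosphonate 13 (PMB removal, hydroxyl-directed reduction of the C2 ketone).
3. Key disconnection: the O11–C6 ether bond and the C3–C4 bond of 13 are made together from acyclic 11 by a base-mediated 1,6-oxa-Michael/1,4-Michael bicyclisation; ring order is ring B (O11–C6), ring A (C3–C4), then the γ-lactone.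
4. Enabling feature: in ring A, C6 and C4 are 1,3-related through C5H2 and C4 carries the lactone carboxyl carbon, so they are the δ- and β-carbons of a 2,4-dienoate; O11 and C3 are 1,4-related through C1 and C2, so with C2 as a ketone they are the hydroxyl oxygen and α′-carbon of a tertiary α-ketol; the one-atom O11 bridge allows only one C1/C6 relationship.
5. 11 ⇐ enal 9 + phosphonoacetate 10 (Knoevenagel) ⇐ (R)-linalool 1 (C1 centre and ten skeletal carbons) by vinyl epoxidation/PMB-alcohol opening, allylic oxidation, asymmetric hydrogenation (C7), double oxidation and Wittig homologation.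

Key step: step 8

Assumption: the carbinol centre made in step 1 is carried as an epimer mixture until it is oxidised in step 5, and the BINAP enantiomer used in step 4 is the one that gives the 7S methyl centre.

**Route**

Step 1
Reactants: 1 (R)-(−)-linalool, (3R)-3,7-dimethylocta-1,6-dien-3-ol
Product: 2 (2R)-6-methyl-2-(oxiran-2-yl)hept-5-en-2-ol (both epimers at the oxirane CH)
Conditions: VO(acac)2 (2 mol %), t-BuOOH (1.2 equiv), PhMe, 0 °C → rt
Reagents that add atoms: tert-butyl hydroperoxide, CC(C)(C)OO
Why: Vanadium-catalysed, hydroxyl-directed epoxidation of the tertiary allylic alcohol should oxidise only the vinyl group and leave the remote trisubstituted alkene; the new oxirane centre need not be controlled because it becomes the C2 ketone.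

Step 2
Reactants: 2 (2R)-6-methyl-2-(oxiran-2-yl)hept-5-en-2-ol; 3 4-methoxybenzyl alcohol
Product: 4 (3R)-1-[(4-methoxyphenyl)methoxy]-3,7-dimethyloct-6-ene-2,3-diol (both C2 epimers)
Conditions: NaH (1.3 equiv), 3 (1.5 equiv), DMF, 60 °C
Reagents that add atoms: 4-methoxybenzyl alcohol (3), COc1ccc(CO)cc1
Why: SN2 opening of the terminal epoxide at its unhindered CH2 carbon by the alkoxide installs the protected O-3 and the future C2 oxygen; any Payne-isomeric internal epoxide is hindered, should revert to the terminal epoxide and be consumed through it, and the tertiary carbinol centre is untouched in either case.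

Step 3
Reactants: 4 (3R)-1-[(4-methoxyphenyl)methoxy]-3,7-dimethyloct-6-ene-2,3-diol
Product: 5 (2E,6R)-8-[(4-methoxyphenyl)methoxy]-2,6-dimethyloct-2-ene-1,6,7-triol (both C7 epimers)
Conditions: SeO2 (0.3 equiv), t-BuOOH (3 equiv), salicylic acid (cat.), CH2Cl2, rt
Reagents that add atoms: tert-butyl hydroperoxide, CC(C)(C)OO (oxygen passed on through catalytic selenium dioxide, O=[Se]=O)
Why: Catalytic SeO2 allylic oxidation (ene reaction, then [2,3]-sigmatropic shift) should hydroxylate the (E)-methyl group of the isopropylidene terminus and give the (E)-2-methylallylic alcohol.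

Step 4
Reactants: 5 (2E,6R)-8-[(4-methoxyphenyl)methoxy]-2,6-dimethyloct-2-ene-1,6,7-triol
Product: 6 (2S,6R)-8-[(4-methoxyphenyl)methoxy]-2,6-dimethyloctane-1,6,7-triol (both C7 epimers)
Conditions: Ru(OAc)2(BINAP) (1 mol %, enantiomer giving the 2S centre of 6), H2 (50 atm), MeOH, rt
Reagents that add atoms: none
Why: Noyori-type hydroxyl-directed asymmetric hydrogenation of the trisubstituted allylic alcohol should set the methyl centre (core C7) by catalyst control; the PMB ether is inert to the ruthenium catalyst.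

Step 5
Reactants: 6 (2S,6R)-8-[(4-methoxyphenyl)methoxy]-2,6-dimethyloctane-1,6,7-triol
Product: 7 (2S,6R)-6-hydroxy-8-[(4-methoxyphenyl)methoxy]-2,6-dimethyl-7-oxooctanal
Conditions: Dess–Martin periodinane (2.5 equiv), CH2Cl2, 0 °C → rt
Reagents that add atoms: none
Why: Dess–Martin oxidation should convert the primary alcohol to the α-methyl aldehyde and the secondary alcohol to the ketone in one operation, under non-basic conditions that spare the tertiary alcohol and the α-stereocentre.

Step 6
Reactants: 7 (2S,6R)-6-hydroxy-8-[(4-methoxyphenyl)methoxy]-2,6-dimethyl-7-oxooctanal; 8 (triphenylphosphoranylidene)acetaldehyde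
Product: 9 (2E,4S,8R)-8-hydroxy-10-[(4-methoxyphenyl)methoxy]-4,8-dimethyl-9-oxodec-2-enal
Conditions: 8 (1.2 equiv), PhMe, 70 °C
Reagents that add atoms: (triphenylphosphoranylidene)acetaldehyde (8), O=CC=P(c1ccccc1)(c1ccccc1)c1ccccc1
Why: Wittig olefination with the stabilised formylmethylene ylide should be selective for the aldehyde over the hindered ketone and give the (E)-enal without a base that could epimerise the adjacent methyl centre.

Step 7
Reactants: 9 (2E,4S,8R)-8-hydroxy-10-[(4-methoxyphenyl)methoxy]-4,8-dimethyl-9-oxodec-2-enal; 10 tert-butyl 2-(diethoxyphosphoryl)acetate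
Product: 11 tert-butyl (4E,6S,10R)-2-(diethoxyphosphoryl)-10-hydroxy-12-[(4-methoxyphenyl)methoxy]-6,10-dimethyl-11-oxododeca-2,4-dienoate (2E/2Z mixture)
Conditions: 10 (1.2 equiv), piperidine (10 mol %), AcOH (10 mol %), 4 Å MS, PhMe, 50 °C
Reagents that add atoms: tert-butyl 2-(diethoxyphosphoryl)acetate (10), CCOP(=O)(OCC)CC(=O)OC(C)(C)C
Why: Knoevenagel condensation of the enal (through its iminium ion) with the phosphonoacetate should give the 2-phosphono-2,4-dienoate; the geometry of the new double bond is irrelevant because that carbon is sp3 after step 8.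

Step 8
Reactants: 11 tert-butyl (4E,6S,10R)-2-(diethoxyphosphoryl)-10-hydroxy-12-[(4-methoxyphenyl)methoxy]-6,10-dimethyl-11-oxododeca-2,4-dienoate
Product: 13 tert-butyl 2-(diethoxyphosphoryl)-2-[(1R,3R,4S,6R,7S)-3-[(4-methoxyphenyl)methoxy]-1,7-dimethyl-2-oxo-11-oxabicyclo[4.4.1]undecan-4-yl]acetate (both epimers at the phosphonate carbon), via oxepane alkylidenephosphonoacetate 12 (not isolated)
Conditions: KOt-Bu (0.2 equiv), t-BuOH/THF (1:4), 0.01 M, −20 °C → rt
Reagents that add atoms: none
Why: Proposed new method: catalytic tert-butoxide deprotonates the tertiary α-ketol hydroxyl, whose alkoxide adds reversibly to the δ-carbon (core C6) of the 2-phosphono-2,4-dienoate (1,6-oxa-Michael); after proton shuttling to the conjugated alkylidene phosphonoacetate 12, the ketone enolate at core C3 (the only enolisable position, C1 being quaternary) adds to the β-carbon (core C4) to give the stabilised phosphonoacetate anion. The closest known reaction types are alkoxide 1,6-additions to 2,4-dienoates, tandem oxa-Michael/Michael annulations and intramolecular Michael additions of ketone enolates to alkylidene malonates and phosphonoacetates. Ring B closes 7-exo-trig through O11–C6 and ring A closes 7-(enolendo)-exo-trig through C3–C4. C6 is set under thermodynamic control by the C1 and C7 centres, because only the 2,7-cis oxepane (side chain trans to the C7 methyl) can be bridged and the reversible oxa-Michael funnels through it; C4 is set by enolate approach to the alkene face that leaves the phosphonoacetate substituent exo to the bicycle, and C3, epimerisable next to the ketone, should settle trans to that substituent. The step needs O- before C-addition and 1,6- before 1,4-addition, which ring size secures (O11→C4 and C3→C6 would need nine- and eight-membered rings); it also needs the C7 centre to survive, hence a catalytic hindered alkoxide, low temperature and high dilution. The phosphonate makes both conjugate additions fast and is the handle for the final methylenation.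

Step 9
Reactants: 13 tert-butyl 2-(diethoxyphosphoryl)-2-[(1R,3R,4S,6R,7S)-3-[(4-methoxyphenyl)methoxy]-1,7-dimethyl-2-oxo-11-oxabicyclo[4.4.1]undecan-4-yl]acetate
Product: 14 tert-butyl 2-(diethoxyphosphoryl)-2-[(1R,3R,4S,6R,7S)-3-hydroxy-1,7-dimethyl-2-oxo-11-oxabicyclo[4.4.1]undecan-4-yl]acetate
Conditions: DDQ (1.3 equiv), CH2Cl2/pH 7 buffer (10:1), 0 °C → rt
Reagents that add atoms: none
Why: Oxidative PMB ether cleavage (benzylic hydride abstraction, then hydrolysis of the hemiacetal) should free O-3 without touching the ketone, the phosphonate or the tert-butyl ester.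

Step 10
Reactants: 14 tert-butyl 2-(diethoxyphosphoryl)-2-[(1R,3R,4S,6R,7S)-3-hydroxy-1,7-dimethyl-2-oxo-11-oxabicyclo[4.4.1]undecan-4-yl]acetate
Product: 15 tert-butyl 2-(diethoxyphosphoryl)-2-[(1R,2S,3R,4S,6R,7S)-2,3-dihydroxy-1,7-dimethyl-11-oxabicyclo[4.4.1]undecan-4-yl]acetate
Conditions: Me4NBH(OAc)3 (5 equiv), MeCN/AcOH (1:1), −30 → 0 °C
Reagents that add atoms: none
Why: Saksena–Evans-type hydroxyl-directed reduction: the 3-hydroxyl exchanges onto boron and should deliver hydride intramolecularly to its own face of the C2 ketone, giving the 2,3-trans-diol and so the C2 configuration.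

Step 11
Reactants: 15 tert-butyl 2-(diethoxyphosphoryl)-2-[(1R,2S,3R,4S,6R,7S)-2,3-dihydroxy-1,7-dimethyl-11-oxabicyclo[4.4.1]undecan-4-yl]acetate
Product: 17 trans-fused α-(diethoxyphosphoryl)-γ-butyrolactone closed between O-3 and C4 of the (1R,2S,3R,4S,6R,7S)-2-hydroxy-1,7-dimethyl-11-oxabicyclo[4.4.1]undecane core, via hydroxy acid 16 (not isolated)
Conditions: TFA/CH2Cl2 (1:4), rt; then PhMe, 60 °C
Reagents that add atoms: none
Why: Acidolysis of the tert-butyl ester (loss of isobutene) gives the γ-hydroxy acid, which should lactonise on the secondary 3-hydroxyl to the five-membered trans-fused lactone (the neopentyl 2-hydroxyl would give a six-membered ring).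

Step 12
Reactants: 17 α-phosphono γ-lactone with free 2-hydroxyl; 18 3-methylbutanoic anhydride
Product: 19 2-O-(3-methylbutanoyl) derivative of 17
Conditions: 18 (3 equiv), DMAP (0.2 equiv), pyridine, CH2Cl2, rt → 40 °C
Reagents that add atoms: 3-methylbutanoic anhydride (18), CC(C)CC(=O)OC(=O)CC(C)C
Why: DMAP-catalysed acyl transfer from the anhydride to the one remaining, hindered secondary alcohol installs the isovalerate with retention at C2.

Step 13
Reactants: 19 2-O-(3-methylbutanoyl) α-phosphono γ-lactone; 20 formaldehyde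
Product: 21 target CNP0274454.1, the 2-O-(3-methylbutanoyl) trans-fused α-methylene-γ-butyrolactone (O-3/C4) on the (1R,2S,3R,4R,6R,7S)-1,7-dimethyl-11-oxabicyclo[4.4.1]undecane core
Conditions: 37 % aq. CH2O (excess), K2CO3 (2 equiv), THF, 0 °C → rt
Reagents that add atoms: formaldehyde (20), C=O
Why: Horner–Wadsworth–Emmons olefination of the α-phosphono lactone with formaldehyde under mild carbonate conditions should give the α-methylene lactone, remove the phosphonate and erase the epimeric centre while the isovalerate survives.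

**Compound list**

1 | (R)-(−)-linalool, (3R)-3,7-dimethylocta-1,6-dien-3-ol | O[C@](C)(CCC=C(C)C)C=C | starting material
2 | (2R)-6-methyl-2-(oxiran-2-yl)hept-5-en-2-ol (oxirane epimers) | O[C@](C)(CCC=C(C)C)C1CO1 | intermediate
3 | 4-methoxybenzyl alcohol | COc1ccc(CO)cc1 | starting material
4 | (3R)-1-[(4-methoxyphenyl)methoxy]-3,7-dimethyloct-6-ene-2,3-diol (C2 epimers) | O[C@](C)(CCC=C(C)C)C(O)COCc1ccc(OC)cc1 | intermediate
5 | (2E,6R)-8-[(4-methoxyphenyl)methoxy]-2,6-dimethyloct-2-ene-1,6,7-triol (C7 epimers) | O[C@](C)(CC/C=C(\C)CO)C(O)COCc1ccc(OC)cc1 | intermediate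
6 | (2S,6R)-8-[(4-methoxyphenyl)methoxy]-2,6-dimethyloctane-1,6,7-triol (C7 epimers) | O[C@](C)(CCC[C@@H](CO)C)C(O)COCc1ccc(OC)cc1 | intermediate
7 | (2S,6R)-6-hydroxy-8-[(4-methoxyphenyl)methoxy]-2,6-dimethyl-7-oxooctanal | O[C@](C)(CCC[C@@H](C=O)C)C(=O)COCc1ccc(OC)cc1 | intermediate
8 | (triphenylphosphoranylidene)acetaldehyde | O=CC=P(c1ccccc1)(c1ccccc1)c1ccccc1 | starting material
9 | (2E,4S,8R)-8-hydroxy-10-[(4-methoxyphenyl)methoxy]-4,8-dimethyl-9-oxodec-2-enal | O[C@](C)(CCC[C@@H](/C=C/C=O)C)C(=O)COCc1ccc(OC)cc1 | intermediate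
10 | tert-butyl 2-(diethoxyphosphoryl)acetate | CCOP(=O)(OCC)CC(=O)OC(C)(C)C | starting material
11 | tert-butyl (4E,6S,10R)-2-(diethoxyphosphoryl)-10-hydroxy-12-[(4-methoxyphenyl)methoxy]-6,10-dimethyl-11-oxododeca-2,4-dienoate (2E/2Z) | O[C@](C)(CCC[C@@H](/C=C/C=C(P(=O)(OCC)OCC)C(=O)OC(C)(C)C)C)C(=O)COCc1ccc(OC)cc1 | intermediate
12 | tert-butyl 2-(diethoxyphosphoryl)-4-[(2R,3S,7R)-7-{2-[(4-methoxyphenyl)methoxy]acetyl}-3,7-dimethyloxepan-2-yl]but-2-enoate | CCOP(=O)(OCC)C(C(=O)OC(C)(C)C)=CC[C@H]1O[C@](C)(CCC[C@@H]1C)C(=O)COCc1ccc(OC)cc1 | intermediate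
13 | tert-butyl 2-(diethoxyphosphoryl)-2-[(1R,3R,4S,6R,7S)-3-[(4-methoxyphenyl)methoxy]-1,7-dimethyl-2-oxo-11-oxabicyclo[4.4.1]undecan-4-yl]acetate (epimers at the phosphonate carbon) | CCOP(=O)(OCC)C(C(=O)OC(C)(C)C)[C@H]1C[C@H]2O[C@](C)(CCC[C@@H]2C)C(=O)[C@@H]1OCc1ccc(OC)cc1 | intermediate
14 | tert-butyl 2-(diethoxyphosphoryl)-2-[(1R,3R,4S,6R,7S)-3-hydroxy-1,7-dimethyl-2-oxo-11-oxabicyclo[4.4.1]undecan-4-yl]acetate | CCOP(=O)(OCC)C(C(=O)OC(C)(C)C)[C@H]1C[C@H]2O[C@](C)(CCC[C@@H]2C)C(=O)[C@@H]1O | intermediate
15 | tert-butyl 2-(diethoxyphosphoryl)-2-[(1R,2S,3R,4S,6R,7S)-2,3-dihydroxy-1,7-dimethyl-11-oxabicyclo[4.4.1]undecan-4-yl]acetate | CCOP(=O)(OCC)C(C(=O)OC(C)(C)C)[C@H]1C[C@H]2O[C@](C)(CCC[C@@H]2C)[C@@H](O)[C@@H]1O | intermediate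
16 | 2-(diethoxyphosphoryl)-2-[(1R,2S,3R,4S,6R,7S)-2,3-dihydroxy-1,7-dimethyl-11-oxabicyclo[4.4.1]undecan-4-yl]acetic acid | CCOP(=O)(OCC)C(C(=O)O)[C@H]1C[C@H]2O[C@](C)(CCC[C@@H]2C)[C@@H](O)[C@@H]1O | intermediate
17 | γ-lactone of 16 closed on O-3 (trans-fused α-(diethoxyphosphoryl)-γ-butyrolactone, free 2-OH) | CCOP(=O)(OCC)C1C(=O)O[C@@H]2[C@@H]1C[C@H]1O[C@](C)(CCC[C@@H]1C)[C@H]2O | intermediate
18 | 3-methylbutanoic anhydride | CC(C)CC(=O)OC(=O)CC(C)C | starting material
19 | 2-O-(3-methylbutanoyl) derivative of 17 | CCOP(=O)(OCC)C1C(=O)O[C@@H]2[C@@H]1C[C@H]1O[C@](C)(CCC[C@@H]1C)[C@H]2OC(=O)CC(C)C | intermediate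
20 | formaldehyde | C=O | starting material
21 | CNP0274454.1 | C=C1C(=O)O[C@@H]2[C@@H]1C[C@H]1O[C@](C)(CCC[C@@H]1C)[C@H]2OC(=O)CC(C)C | target

Total step count: 13. Longest linear sequence: 13 steps (1 → 21).

**Steps most likely to fail**

Step 8 (Proposed new method). What may go wrong: deprotonation at the allylic CHMe position of the dienyl phosphonoacetate (epimerisation of C7 or migration of the diene) or intermolecular conjugate addition may outrun the slow 7-exo oxa-Michael, or the cascade may stall after the first ring. Fallback with known reactions, each bond made in its own step: it sets out from enal 9. Amine-catalysed (pyrrolidine/PhCO2H, iminium activation, no strong base) intramolecular oxa-Michael addition of the tertiary alcohol to the enal should close ring B under thermodynamic control and give 2-[(2R,3S,7R)-7-{2-[(4-methoxyphenyl)methoxy]acetyl}-3,7-dimethyloxepan-2-yl]acetaldehyde F1. Knoevenagel condensation of F1 with 10 (piperidine/AcOH) should then give the alkylidene phosphonoacetate 12, now isolated. Ring A is closed separately by soft enolisation of the ketone (MgBr2·OEt2, i-Pr2NEt, CH2Cl2) and intramolecular Michael addition, returning to the route at 13.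

Step 10. What may go wrong: external, non-directed hydride delivery to the face opposite the 3-hydroxyl (or no reduction of the hindered ketone under the mild directed conditions) would give the 2,3-cis-diol. Fallback by catalyst control instead of substrate direction: it sets out from 13, with the PMB ether still in place. Corey–Bakshi–Shibata reduction (Me-CBS oxazaborolidine of the enantiomer that adds hydride to the required face, BH3·SMe2, THF) should give tert-butyl 2-(diethoxyphosphoryl)-2-[(1R,2S,3R,4S,6R,7S)-2-hydroxy-3-[(4-methoxyphenyl)methoxy]-1,7-dimethyl-11-oxabicyclo[4.4.1]undecan-4-yl]acetate F2. DDQ cleavage of the PMB ether then returns to the route at 15.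

Step 4. What may go wrong: poor enantioface discrimination on the 2-methyl-substituted allylic alcohol (the established substrates carry the methyl group on the distal alkene carbon). Fallback by biocatalytic conjugate reduction: it sets out from 5. MnO2 (CH2Cl2) should oxidise only the allylic alcohol to (2E,6R)-6,7-dihydroxy-8-[(4-methoxyphenyl)methoxy]-2,6-dimethyloct-2-enal F3. An ene-reductase of the Old Yellow Enzyme family (NADPH recycled with glucose/glucose dehydrogenase, pH 7 buffer) should reduce the C=C bond to (2S,6R)-6,7-dihydroxy-8-[(4-methoxyphenyl)methoxy]-2,6-dimethyloctanal F4. NaBH4 added to the same pot, before the α-centre can epimerise, returns to the route at 6.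

**Further compounds**

F1 | step 8 | 2-[(2R,3S,7R)-7-{2-[(4-methoxyphenyl)methoxy]acetyl}-3,7-dimethyloxepan-2-yl]acetaldehyde | O=CC[C@H]1O[C@](C)(CCC[C@@H]1C)C(=O)COCc1ccc(OC)cc1
F2 | step 10 | tert-butyl 2-(diethoxyphosphoryl)-2-[(1R,2S,3R,4S,6R,7S)-2-hydroxy-3-[(4-methoxyphenyl)methoxy]-1,7-dimethyl-11-oxabicyclo[4.4.1]undecan-4-yl]acetate | CCOP(=O)(OCC)C(C(=O)OC(C)(C)C)[C@H]1C[C@H]2O[C@](C)(CCC[C@@H]2C)[C@@H](O)[C@@H]1OCc1ccc(OC)cc1
F3 | step 4 | (2E,6R)-6,7-dihydroxy-8-[(4-methoxyphenyl)methoxy]-2,6-dimethyloct-2-enal | O[C@](C)(CC/C=C(\C)C=O)C(O)COCc1ccc(OC)cc1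
F4 | step 4 | (2S,6R)-6,7-dihydroxy-8-[(4-methoxyphenyl)methoxy]-2,6-dimethyloctanal | O[C@](C)(CCC[C@@H](C=O)C)C(O)COCc1ccc(OC)cc1
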